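## The problem

The target, [(3R,4S,5R,6S)-5-(benzoyloxy)-3,4,6-trihydroxycyclohex-1-en-1-yl]methyl benzoate (11), is a single cyclohexene in which C1 is the alkene carbon bearing the benzoyloxymethyl carbon C7, C2 is the alkene CH, and C3, C4, C5 and C6 each carry oxygen. The carbon skeleton is trivial, so the synthesis is a matter of oxygenation, stereochemistry and telling five oxygens apart. The four contiguous stereocentres stand C3/C4 trans, C4/C5 cis and C5/C6 trans, and a single enantiomer is wanted, so at least one centre must come from a chiral source and relay the rest. C5 is the natural relay: a free hydroxyl there is allylic to a C3=C4 bond and can deliver oxygen to C4 on its own face, after which C3 follows by backside attack, whereas C6, trans to C5 and next to the C1–C7 unit, cannot be reached this way and is best acquired together with C5. Two oxygens are benzoylated (secondary C5, primary allylic C7) and three are free, so at some stage the C5 hydroxyl must be the only free one. The benzoates are base-labile and can migrate to the cis C4 hydroxyl or to C6–OH, the allylic carbinols at C3 and C6 ionise in strong acid, any cyclohexadienediol precursor aromatises by loss of water, and a vinyl oxirane opens readily under acid. The enabling feature is that, once the C3 and C4 hydroxyls are set aside, the C1–C7 unit with trans C5/C6 oxygens is the reduced form of the microbial (5S,6S)-trans-dihydrodiol acid 2, and the trans C3/C4 diol with C4–O cis to C5–O is exactly what hydration of a C3–C4 oxirane lying cis to the C5 hydroxyl gives.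

## Retrosynthesis

**11 to 10 and 7.** The C7–O acyl bond is cut last, giving tetrol monobenzoate 10 and benzoyl chloride 7. A primary allylic hydroxyl can be acylated beside three secondary ones by rate alone, whereas leaving the C5 ester to the end would mean picking one secondary hydroxyl out of four. The forward step must stop at mono-acylation and must not move the C5 benzoate.

**10 to 8 (through 9).** The C3–O bond and the two acetal C–O bonds are cut, leading to epoxy benzoate 8. C3 is chosen over C4 because it is allylic, and anti attack there gives the trans-diaxial diol in the half-chair held by the fused dioxane, so electronic and stereoelectronic preferences agree. Precursor 8 has one free-hydroxyl problem fewer and hides C6–O and C7–O in one ring. The forward reaction must invert C3 cleanly, leave the ester alone, and then release the acetal (diol acetonide 9 is the expected transient).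

**8 to 6 and 7.** The C5–O acyl bond is cut here because in epoxy alcohol 6 the C5 hydroxyl is the only free one. The forward acylation needs only to spare the oxirane.

**6 to 5 (key disconnection).** The C3–O and C4–O bonds of the oxirane are cut, giving dienol acetonide 5. This removes one ring and two stereocentres and leaves a conjugated diene whose only free hydroxyl is at C5. A cis-dihydroxylation would give the wrong C3/C4 relationship, and an undirected epoxidation of a C5 ester would favour the face away from C5–O. The forward reaction must choose C3=C4 over C1=C2 and the face of C5–OH.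

**5 to 4.** The acetal C–O bonds are cut to triol 4. C6–O and C7–O are 1,3-related and close a six-membered acetal, whereas the trans C5/C6 pair on a cyclohexadiene cannot be bridged by a five-membered one. One operation therefore isolates C5–OH. The forward step must be mild enough not to dehydrate the dienediol.

**4 to 3 to 2.** C7 is returned to the carboxyl oxidation level: triol 4 comes from methyl ester 3 by hydride reduction, and 3 from acid 2 by O-methylation. No stereocentre is involved, and both steps must avoid acid.

**2 to 1.** Acid 2 already holds C1–C7 and the (5S,6S) centres. It is a shikimate-pathway metabolite and is traced to D-glucose 1 by fermentation, its seven carbons being drawn from two glucose molecules by the cell, so no chemical asymmetric step is needed.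

## Roads not taken

Alternative 1: The ring would be cut at C1–C2 and C5–C6 and built by a Diels–Alder reaction of furan A1 with 2-bromoacrolein A2 under a chiral B-butyl oxazaborolidinone derived from N-tosyl-tryptophan. This gives the 7-oxanorbornene bromo aldehyde A3, whose oxygen bridge would later be opened to reveal the cyclohexene.
- Merits: A1 and A2 are bulk chemicals, the absolute configuration comes from a catalyst, either enantiomer is accessible, and the bridge supplies the C5 oxygen.
- Weak points: only the C5 bridgehead of A3 survives as a stereocentre. The other bridgehead becomes sp2 C2, and the bromo aldehyde centre at C6 is erased on conversion to a carbonyl. The formyl carbon sits on C6 and is not C7, so C7 must be attached to C1 by a separate C–C bond formation. C3, C4 and C6 all remain to be set by substrate control, and furan cycloadducts revert easily.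
- Comparison: this road is better in starting-material availability and needs no fermentation. The chosen plan sets against that a first intermediate holding all seven carbons with C5 and C6 in place, and roughly half the step count.

Alternative 2: The C4–O and C5–O bonds would be cut back to benzyl benzoate A4. Under visible light the triazolinedione A5, which is 4-methyl-1,2,4-triazoline-3,5-dione, adds across C3 and C6 of the benzyl ring of A4 in a (4+2) sense. OsO4 with a chiral diamine then dihydroxylates the disubstituted alkene anti to the bridge in the same flask, giving the urazole-bridged cis-diol A6.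
- Merits: it is by far the shortest opening. A4 is a commodity that already carries the C7 benzoate, A5 is a shelf reagent, the cis C4/C5 diol is set at once, and C1=C2 stays in place.
- Weak points: the cycloadduct of A5 with a monosubstituted arene is chiral but forms as a racemate, so the osmium reagent can only resolve it, and absolute control is indirect. The nitrogens that A5 places at C3 and C6 must then be replaced by oxygen on the face the bridge occupied, with net retention at two centres, for which no direct method exists. C4–OH and C5–OH emerge together and must be told apart for mono-benzoylation.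
- Comparison: this road is better up to A6 and needs no biotechnology. The chosen plan sets against it enzyme-fixed absolute configuration, every oxygen arriving with its final configuration, and a C5 hydroxyl that is acylated while it is the only free one.

Alternative 3: The C1–C6 bond would be cut, and the ring closed by an intramolecular Morita–Baylis–Hillman reaction of the enoate aldehyde A8, made from D-arabinose A7. PMe3 adds to C2, the C1 enolate attacks the C6 aldehyde, and phosphine loss gives the cyclohexene ester A9.
- Merits: C3, C4 and C5 come from the catalogue sugar A7 with the correct absolute configuration, C7 is already present as the ester carbon, and the cis C4/C5 pair is held as an acetonide.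
- Weak points: A8 requires several protecting-group and redox steps on A7. As an α,β-dialkoxy aldehyde it is prone to epimerisation at C5 and β-elimination under the nucleophilic conditions. The C6 carbinol is set by substrate control alone and must come out trans to C5–O. After A9 the acetonide frees C4–OH and C5–OH together, so the C5 ester again needs a selective acylation of a cis-diol, and the ester reduction and C7 benzoylation need further protecting-group moves.
- Comparison: this road takes three stereocentres from the chiral pool against two in the chosen plan and avoids fermentation. The chosen plan answers with a secured trans C5/C6 pair, a uniquely addressable C5 hydroxyl and a much shorter sequence.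

Key step: step 5

Assumption: the whole-cell catalyst of step 1 is an Escherichia coli strain that overexpresses isochorismate synthase (entC) and isochorismatase (entB) and lacks the 2,3-dihydro-2,3-dihydroxybenzoate dehydrogenase (entA), made by standard cloning; intermediates are described with the carbocycle locants C1–C7 of the target.

## Route

Step 1
Reactants: 1 D-glucose
Product: 2 (5S,6S)-5,6-dihydroxycyclohexa-1,3-diene-1-carboxylic acid
Conditions: E. coli (entC and entB overexpressed; entA deleted) whole cells, glucose/mineral-salts fed-batch, aerated, 37 °C, pH 7; cell-free broth on anion exchanger, aq. HCO2H elution, lyophilisation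
Reagents that add atoms: D-glucose (second molecule of 1), OC[C@@H](O)[C@@H](O)[C@H](O)[C@@H](O)C=O; water, O
Why: Whole-cell biosynthesis along the shikimate pathway, in which erythrose 4-phosphate from one glucose and phosphoenolpyruvate from a second supply the seven carbons (idealised net equation 2 C6H12O6 + 5/2 O2 → C7H8O4 + pyruvic acid + 2 CO2 + 6 H2O). Isochorismate synthase converts chorismate by an SN2′-type exchange that brings water to C6, isochorismatase hydrolyses the enol ether on C5–O with release of pyruvate, and the missing dehydrogenase prevents aromatisation. C5 is inherited from chorismate and C6 is set by the synthase, so the (5S,6S) configuration is enzyme-controlled.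

Step 2
Reactants: 2 (5S,6S)-5,6-dihydroxycyclohexa-1,3-diene-1-carboxylic acid
Product: 3 methyl (5S,6S)-5,6-dihydroxycyclohexa-1,3-diene-1-carboxylate
Conditions: MeI (1.5 equiv), KHCO3 (1.5 equiv), DMF, rt
Reagents that add atoms: iodomethane, CI
Why: SN2 O-alkylation of the carboxylate; the weak base leaves the hydroxyls unalkylated and the near-neutral medium avoids acid-promoted dehydration of the dihydrodiol.

Step 3
Reactants: 3 methyl (5S,6S)-5,6-dihydroxycyclohexa-1,3-diene-1-carboxylate
Product: 4 (1S,2S)-3-(hydroxymethyl)cyclohexa-3,5-diene-1,2-diol
Conditions: iBu2AlH (5 equiv), THF, −78 → 0 °C; MeOH, then Na2SO4·10H2O, filtration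
Reagents that add atoms: none
Why: 1,2-Reduction of a conjugated ester to the allylic alcohol by iBu2AlH; the two hydroxyls are first converted to aluminium alkoxides, hence the excess, and the non-aqueous quench spares the water-soluble, acid-sensitive triol. The stereocentres are untouched.

Step 4
Reactants: 4 (1S,2S)-3-(hydroxymethyl)cyclohexa-3,5-diene-1,2-diol
Product: 5 (8S,8aS)-2,2-dimethyl-8,8a-dihydro-4H-1,3-benzodioxin-8-ol (acetonide across C6–O/C7–O; C5–OH free)
Conditions: 2-methoxypropene (1.3 equiv), PPTS (5 mol %), DMF, 0 °C; Et3N quench
Reagents that add atoms: 2-methoxypropene, COC(C)=C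
Why: Kinetic acetalisation with an enol ether: the primary C7 hydroxyl adds first and the mixed acetal closes onto the neighbouring C6 hydroxyl to a six-membered dioxane, as in 4,6-O-isopropylidene formation on pyranosides. A trans-fused dioxolane across C5/C6 is strained, so C5–OH stays free; the weak acid at 0 °C should not trigger aromatisation.

Step 5
Reactants: 5 (8S,8aS)-2,2-dimethyl-8,8a-dihydro-4H-1,3-benzodioxin-8-ol
Product: 6 (3S,4R,5R,6S)-3,4-epoxy-6,7-O-isopropylidene-1-(hydroxymethyl)cyclohex-1-ene-5,6-diol (carbocycle locants; oxirane cis to C5–OH and trans to C6–O; C1=C2 retained)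
Conditions: VO(acac)2 (5 mol %), tBuOOH (1.3 equiv, anhydrous in decane), CH2Cl2, 0 °C → rt; chromatography on Et3N-washed silica
Reagents that add atoms: tert-butyl hydroperoxide, CC(C)(C)OO
Why: VO(acac)2 is oxidised by tBuOOH to a pentavalent vanadium alkoxide that exchanges ligands with the C5 hydroxyl of 5 and with the hydroperoxide; the bound peroxide oxygen is then transferred in one concerted step to the C3=C4 alkene held beside it. The closest known reaction type is the vanadium-catalysed syn epoxidation of cyclic allylic alcohols, established for cyclohexenols and conjugated dienols. The oxirane closes by a formal (2+1) oxygen-atom transfer in which the C3–O and C4–O bonds form suprafacially on one oxygen, not by cyclisation of a chain. C3 and C4 are created together as (3S,4R), both controlled by the C5 stereocentre through the vanadate tether, so the new oxygen lies cis to C5–OH and trans to C6–O. The step needs chemoselectivity for C3=C4 over C1=C2, and the substrate provides it: only C3=C4 has a free allylic hydroxyl, while C1=C2 is merely homoallylic to it and is inductively deactivated by its own allylic oxygens at C6 and C7, both tied in the dioxane. The dioxane fusion holds C5–OH pseudoequatorial, a geometry that still directs syn but reacts more slowly than a pseudoaxial carbinol, so anhydrous oxidant, low temperature and prompt work-up are specified to limit carbinol oxidation and opening of the vinyl oxirane.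

Step 6
Reactants: 6 (3S,4R,5R,6S)-3,4-epoxy-6,7-O-isopropylidene-1-(hydroxymethyl)cyclohex-1-ene-5,6-diol; 7 benzoyl chloride
Product: 8 (3S,4S,5R,6S)-5-O-benzoyl-3,4-epoxy-6,7-O-isopropylidene-1-(hydroxymethyl)cyclohex-1-ene-5,6-diol (carbocycle locants; oxirane cis to C5–OBz)
Conditions: BzCl (1.2 equiv), Et3N (2 equiv), 4-(dimethylamino)pyridine (10 mol %), CH2Cl2, 0 °C
Reagents that add atoms: benzoyl chloride (7), O=C(Cl)c1ccccc1
Why: Nucleophile-catalysed acylation of the only free hydroxyl; the oxirane and the acetal are inert to the cold, buffered, non-aqueous medium. The change of descriptor at C4 is a priority change only.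

Step 7
Reactants: 8 (3S,4S,5R,6S)-5-O-benzoyl-3,4-epoxy-6,7-O-isopropylidene-1-(hydroxymethyl)cyclohex-1-ene-5,6-diol
Product: 10 (1R,2S,5R,6S)-2,5,6-trihydroxy-3-(hydroxymethyl)cyclohex-3-en-1-yl benzoate, via diol acetonide benzoate 9 (not isolated)
Conditions: 0.05 M aq. HClO4/THF 1:3, 0 °C → rt; NaHCO3
Reagents that add atoms: water, O
Why: Acid-catalysed hydrolysis of a vinyl oxirane: water attacks allylic C3 anti to the protonated oxygen (inversion at C3, C4 retained), which is also the trans-diaxial Fürst–Plattner mode in the half-chair biased by the fused dioxane. The C5 benzoate is cis to the oxirane and cannot participate from the rear. The isopropylidene acetal of 9 then hydrolyses in the same medium, and dilute acid does not promote acyl migration.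

Step 8
Reactants: 10 (1R,2S,5R,6S)-2,5,6-trihydroxy-3-(hydroxymethyl)cyclohex-3-en-1-yl benzoate; 7 benzoyl chloride
Product: 11 [(3R,4S,5R,6S)-5-(benzoyloxy)-3,4,6-trihydroxycyclohex-1-en-1-yl]methyl benzoate
Conditions: BzCl (1.05 equiv), 2,4,6-collidine (2 equiv), CH2Cl2/THF, −78 → −40 °C
Reagents that add atoms: benzoyl chloride (7), O=C(Cl)c1ccccc1
Why: Rate-selective acylation of the primary allylic hydroxyl over three secondary ones with an acyl chloride and a hindered pyridine base at low temperature; the weak base and the cold suppress benzoate migration. No stereocentre is touched.

## Compound list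

1 | D-glucose | OC[C@@H](O)[C@@H](O)[C@H](O)[C@@H](O)C=O | starting material
2 | (5S,6S)-5,6-dihydroxycyclohexa-1,3-diene-1-carboxylic acid | OC(=O)C1=CC=C[C@H](O)[C@H]1O | intermediate
3 | methyl (5S,6S)-5,6-dihydroxycyclohexa-1,3-diene-1-carboxylate | COC(=O)C1=CC=C[C@H](O)[C@H]1O | intermediate
4 | (1S,2S)-3-(hydroxymethyl)cyclohexa-3,5-diene-1,2-diol | OCC1=CC=C[C@H](O)[C@H]1O | intermediate
5 | (8S,8aS)-2,2-dimethyl-8,8a-dihydro-4H-1,3-benzodioxin-8-ol | CC1(C)OCC2=CC=C[C@H](O)[C@H]2O1 | intermediate
6 | (3S,4R,5R,6S)-3,4-epoxy-6,7-O-isopropylidene-1-(hydroxymethyl)cyclohex-1-ene-5,6-diol (carbocycle locants) | CC1(C)OCC2=C[C@@H]3O[C@@H]3[C@H](O)[C@H]2O1 | intermediate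
7 | benzoyl chloride | O=C(Cl)c1ccccc1 | starting material
8 | (3S,4S,5R,6S)-5-O-benzoyl-3,4-epoxy-6,7-O-isopropylidene-1-(hydroxymethyl)cyclohex-1-ene-5,6-diol (carbocycle locants) | CC1(C)OCC2=C[C@@H]3O[C@@H]3[C@H](OC(=O)c4ccccc4)[C@H]2O1 | intermediate
9 | (3R,4S,5S,6S)-5-O-benzoyl-6,7-O-isopropylidene-1-(hydroxymethyl)cyclohex-1-ene-3,4,5,6-tetrol (carbocycle locants; diol acetonide benzoate) | CC1(C)OCC2=C[C@@H](O)[C@H](O)[C@H](OC(=O)c3ccccc3)[C@H]2O1 | intermediate
10 | (1R,2S,5R,6S)-2,5,6-trihydroxy-3-(hydroxymethyl)cyclohex-3-en-1-yl benzoate | OCC1=C[C@@H](O)[C@H](O)[C@H](OC(=O)c2ccccc2)[C@H]1O | intermediate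
11 | [(3R,4S,5R,6S)-5-(benzoyloxy)-3,4,6-trihydroxycyclohex-1-en-1-yl]methyl benzoate | O=C(OCC1=C[C@@H](O)[C@H](O)[C@H](OC(=O)c2ccccc2)[C@H]1O)c1ccccc1 | target

## Step count and risks

Total steps: 8. Longest linear sequence: 8 (from D-glucose 1; benzoyl chloride 7 enters twice).

**Step 5 (key step).** The most likely failure is slow oxygen transfer from the pseudoequatorial C5 vanadate. That gives time for oxidation of the carbinol (followed by tautomerisation to a phenol) or for Lewis-acid opening of the vinyl oxirane by tert-butanol. Fallback: move the hydroxyl-directed epoxidation to the dienoate stage, where the C1=C2 bond is conjugated to the ester and inert to electrophilic oxidants. Setting out from 3, buffered 3-chloroperoxybenzoic acid (NaHCO3, CH2Cl2, 0 °C) should epoxidise only C3=C4 under hydrogen-bond direction by the allylic C5 hydroxyl (Henbest-type, well suited to a pseudoequatorial carbinol). This gives the epoxy diol ester F1. iBu2AlH at −78 °C would reduce the ester to the epoxy triol F2, and acetalisation as in step 4 returns to the route at 6.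

**Step 4.** The most likely failure is acid-promoted ionisation at the doubly allylic C5 carbinol and loss of water with aromatisation. A lesser one is partial acetal formation at C5–OH. Fallback: a base-mediated cyclic silylene in place of the acetal. Setting out from 4, tBu2Si(OTf)2 and 2,6-lutidine (DMF, −40 °C) should bridge the 1,3-related C6 and C7 oxygens to the silylene dienol F3. The conditions of step 5 would give the silylene epoxy alcohol F4, and those of step 6 the silylene epoxy benzoate F5. Dilute aqueous HClO4 would open only the oxirane to the silylene diol benzoate F6, and HF·pyridine (THF, 0 °C) would remove the silylene and return to the route at 10.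

**Step 7.** The most likely failure is carbocation character at C3, which allows attack on the oxirane face (cis-diol) or at C1 with allylic transposition. This is more likely if the acetal is lost before the oxirane opens and the conformational bias disappears. Migration of the benzoate to the newly freed cis C4 hydroxyl is a further risk. Fallback: a true SN2 opening before the ester is present. Setting out from 6, aqueous NaOH in 1,4-dioxane at 80 °C should open the oxirane at C3 by anti attack of hydroxide; the C5 alkoxide is cis to the oxirane and cannot undergo Payne rearrangement. This gives the triol acetonide F7. Its cis C4/C5 diol would form a stannylene acetal with Bu2SnO, and BzCl would acylate the equatorial C5 oxygen, returning to the route at 9. Intermediate 9 would then be taken to 10 with 80% aqueous acetic acid.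

**Step 8.** The most likely failure is over-acylation at the allylic C3 or C6 hydroxyls, or base-promoted benzoate migration (C5 to C4, C7 to C6). Fallback: enzyme-controlled acyl transfer in place of rate control. Setting out from 10, immobilised Candida antarctica lipase B with vinyl benzoate (THF, 40 °C) should acylate only the primary hydroxyl under neutral conditions and arrive directly at 11; no new compound is made.

## Further compounds

F1 | step 5 | methyl (3S,4R,5R,6S)-3,4-epoxy-5,6-dihydroxycyclohex-1-ene-1-carboxylate (carbocycle locants; oxirane cis to C5–OH) | COC(=O)C1=C[C@@H]2O[C@@H]2[C@H](O)[C@H]1O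
F2 | step 5 | (3S,4R,5R,6S)-3,4-epoxy-1-(hydroxymethyl)cyclohex-1-ene-5,6-diol (carbocycle locants) | OCC1=C[C@@H]2O[C@@H]2[C@H](O)[C@H]1O
F3 | step 4 | (8S,8aS)-2,2-di-tert-butyl-8,8a-dihydro-4H-1,3,2-benzodioxasilin-8-ol | CC(C)(C)[Si]1(C(C)(C)C)OCC2=CC=C[C@H](O)[C@H]2O1
F4 | step 4 | C3–C4 oxirane of F3 cis to C5–OH (silylene epoxy alcohol) | CC(C)(C)[Si]1(C(C)(C)C)OCC2=C[C@@H]3O[C@@H]3[C@H](O)[C@H]2O1
F5 | step 4 | C5 benzoate of F4 (silylene epoxy benzoate) | CC(C)(C)[Si]1(C(C)(C)C)OCC2=C[C@@H]3O[C@@H]3[C@H](OC(=O)c4ccccc4)[C@H]2O1
F6 | step 4 | trans C3/C4 diol from F5 with the C6–O/C7–O silylene and the C5 benzoate (silylene diol benzoate) | CC(C)(C)[Si]1(C(C)(C)C)OCC2=C[C@@H](O)[C@H](O)[C@H](OC(=O)c3ccccc3)[C@H]2O1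
F7 | step 7 | 6,7-O-isopropylidene-1-(hydroxymethyl)cyclohex-1-ene-3,4,5,6-tetrol with C3–OH trans to C4–OH and C4–OH cis to C5–OH (triol acetonide) | CC1(C)OCC2=C[C@@H](O)[C@H](O)[C@H](O)[C@H]2O1
F0 | step 8 | none | none
A1 | alternative 1 | furan | c1ccoc1
A2 | alternative 1 | 2-bromoacrolein | C=C(Br)C=O
A3 | alternative 1 | 2-bromo-7-oxabicyclo[2.2.1]hept-5-ene-2-carbaldehyde | O=C[C@]1(Br)C[C@H]2C=C[C@@H]1O2
A4 | alternative 2 | benzyl benzoate | O=C(OCc1ccccc1)c1ccccc1
A5 | alternative 2 | 4-methyl-1,2,4-triazoline-3,5-dione | CN1C(=O)N=NC1=O
A6 | alternative 2 | urazole-bridged C4/C5 cis-diol with nitrogens on C3 and C6 and the C7 benzoate | O=C(OCC1=C[C@@H]2[C@H](O)[C@H](O)[C@H]1N1C(=O)N(C)C(=O)N12)c1ccccc1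
A7 | alternative 3 | D-arabinose | O=C[C@@H](O)[C@H](O)[C@H](O)CO
A8 | alternative 3 | ethyl (Z)-enoate with C3 tert-butyldimethylsilyl ether, C4/C5 acetonide and C6 aldehyde | CCOC(=O)/C=C\[C@@H](O[Si](C)(C)C(C)(C)C)[C@@H]1OC(C)(C)O[C@@H]1C=O
A9 | alternative 3 | ethyl cyclohexenecarboxylate with C6–OH, C3 silyl ether and C4/C5 acetonide | CCOC(=O)C1=C[C@@H](O[Si](C)(C)C(C)(C)C)[C@@H]2OC(C)(C)O[C@@H]2[C@H]1O
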